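**Plan**

1. Retrosynthesis: remove the two benzyl groups; cut the side-chain C5–C1' bond (aryl–carbonyl) to a 5-bromo-dihydrobenzofuran and an (S)-lactic acid Weinreb amide; cut the C2–C3 bond of the dihydrofuran ring (carbene C–H insertion); cut the O1–CH2 ether bond to a bromo-hydroxy-acetophenone and a benzyl bromide.
2. Forward: both arenes are bought and joined as a benzyl aryl ether; the dihydrofuran ring, the only non-aromatic ring, is closed last by a Rh-carbene 1,5 C–H insertion; C2 is then equilibrated to trans; the side chain is attached by aryllithium acylation, reduced and debenzylated.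
3. Enabling feature: C2 lies between ring oxygen O1 and the trioxygenated aryl ring, so in the open ether its CH2 is doubly activated (α-oxy and benzylic) and sits 1,5 to the acetyl carbon (future C3) across O1–C7a–C3a. C3 carries only CH3 and an aryl carbon, so it can be a donor/donor carbene made directly from an acetyl group.
4. Stereochemistry: C3 from the chiral Rh(II) catalyst; C2 relayed from C3 (cis in the insertion, then thermodynamic trans under acid); C2' bought as (S)-lactate; C1' from C2' by chelation-controlled reduction.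

Key step: step 7

Assumption: Rh2(S-PTAD)4 is written as the catalyst enantiomer that gives the (3S) centre; if the sense of induction on this ether is the opposite, Rh2(R-PTAD)4 is used and nothing else changes.

**Route**

Step 1
Reactants: 1 3-hydroxy-4,5-dimethoxybenzaldehyde
Product: 2 3-(benzyloxy)-4,5-dimethoxybenzaldehyde
Conditions: BnBr, K2CO3, DMF, rt
Reagents that add atoms: benzyl bromide, BrCc1ccccc1
Why: Williamson O-benzylation of the only free phenol under mild carbonate conditions, which leaves the aldehyde untouched and installs a group that lasts until the final hydrogenolysis.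

Step 2
Reactants: 2 3-(benzyloxy)-4,5-dimethoxybenzaldehyde
Product: 3 [3-(benzyloxy)-4,5-dimethoxyphenyl]methanol
Conditions: NaBH4, MeOH, 0 °C
Reagents that add atoms: none
Why: Borohydride reduction of an aryl aldehyde to the primary benzylic alcohol, with all ethers inert.

Step 3
Reactants: 3 [3-(benzyloxy)-4,5-dimethoxyphenyl]methanol
Product: 4 1-(benzyloxy)-5-(bromomethyl)-2,3-dimethoxybenzene
Conditions: PBr3, CH2Cl2, 0 °C
Reagents that add atoms: phosphorus tribromide, BrP(Br)Br
Why: Conversion of a primary benzylic alcohol into its bromide through the phosphite ester (SN2 by bromide), fast at 0 °C on this electron-rich ring and harmless to the aryl benzyl ether.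

Step 4
Reactants: 5 1-(2-hydroxy-3-methoxyphenyl)ethanone
Product: 6 1-(5-bromo-2-hydroxy-3-methoxyphenyl)ethanone
Conditions: NBS, MeCN, 0 °C to rt
Reagents that add atoms: N-bromosuccinimide, O=C1CCC(=O)N1Br
Why: Electrophilic aromatic bromination para to the free OH, whose two ortho positions are blocked and whose para carbon is also the one the meta-directing acetyl group favours.

Step 5
Reactants: 6 1-(5-bromo-2-hydroxy-3-methoxyphenyl)ethanone; 4 1-(benzyloxy)-5-(bromomethyl)-2,3-dimethoxybenzene
Product: 7 1-[2-{[3-(benzyloxy)-4,5-dimethoxyphenyl]methoxy}-5-bromo-3-methoxyphenyl]ethanone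
Conditions: K2CO3, DMF, 60 °C
Reagents that add atoms: none
Why: Williamson ether synthesis between the phenoxide of 6 and the primary benzylic bromide 4; carbonate is too weak to form the ketone enolate, so alkylation should occur at oxygen only.

Step 6
Reactants: 7 1-[2-{[3-(benzyloxy)-4,5-dimethoxyphenyl]methoxy}-5-bromo-3-methoxyphenyl]ethanone
Product: 8 (E)-hydrazone of 7
Conditions: N2H4·H2O (10 equiv), AcOH (cat.), EtOH, 80 °C
Reagents that add atoms: hydrazine, NN
Why: Condensation of the aryl methyl ketone with excess hydrazine gives the N-unsubstituted hydrazone (the excess suppresses azine formation); its C=N geometry is irrelevant because it is lost on oxidation.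

Step 7
Reactants: 8 (E)-hydrazone of 7
Product: 10 (2R,3S)-2-[3-(benzyloxy)-4,5-dimethoxyphenyl]-5-bromo-7-methoxy-3-methyl-2,3-dihydro-1-benzofuran (2,3-cis), via aryl(methyl)diazomethane 9 (not isolated)
Conditions: MnO2, CH2Cl2, 0 °C, filter; filtrate added slowly to Rh2(S-PTAD)4 (1 mol %), CH2Cl2, 0 °C to rt
Reagents that add atoms: none
Why: MnO2 dehydrogenates the hydrazone to the aryl(methyl)diazomethane 9, which loses N2 on the dirhodium catalyst to give a donor/donor rhodium carbene at the future C3; this carbene inserts into one of the two enantiotopic C–H bonds of the ArO–CH2–Ar' group (future C2) through a concerted, asynchronous hydride-transfer/C–C-closure transition state. The closest known reaction type is the Rh(II)-carboxylate-catalysed enantioselective intramolecular C–H insertion of donor/donor carbenes, generated from ketone hydrazones, into benzyl aryl ethers to give 2,3-cis-2,3-dihydrobenzofurans. The five-membered O1–C2–C3–C3a–C7a ring closes by 1,5-insertion, that is by forming the C2–C3 bond, the carbene carbon and the CH2 being held in reach by their ortho relationship on the benzo ring. C3 is set by the chiral phthalimido-carboxylate pocket of the catalyst, which selects the carbene face; C2 is set in the same transition state by the choice of which CH2 hydrogen migrates, and the 2,3-cis relationship is the expected kinetic outcome for this class because both substituents turn away from the dirhodium core. The step needs insertion to outrun 1,2-hydride shift from the methyl group (styrene), azine formation and attack on the electron-rich rings: the C2–H bond is doubly activated and the only C–H within 1,5 reach, the donor/donor carbene is weakly electrophilic and therefore selective, and slow addition of cold 9 keeps its concentration low. Only the C3 configuration has to survive into the target, since C2 is corrected in step 8.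

Step 8
Reactants: 10 (2R,3S)-2-[3-(benzyloxy)-4,5-dimethoxyphenyl]-5-bromo-7-methoxy-3-methyl-2,3-dihydro-1-benzofuran
Product: 11 (2S,3S)-2-[3-(benzyloxy)-4,5-dimethoxyphenyl]-5-bromo-7-methoxy-3-methyl-2,3-dihydro-1-benzofuran (2,3-trans)
Conditions: BF3·OEt2 (0.3 equiv), CH2Cl2, 0 °C to rt
Reagents that add atoms: none
Why: Acid-mediated cis-to-trans epimerization of a 2-aryl-2,3-dihydrobenzofuran: reversible heterolysis of the benzylic C2–O1 bond (boron held between O1 and the 7-OMe, cation stabilised by the para-methoxy group of the 2-aryl ring) and reclosure equilibrate C2 only, so the untouched (3S) centre should relay the thermodynamically preferred trans (2S) configuration.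

Step 9
Reactants: 12 (S)-2-(benzyloxy)propanoic acid
Product: 14 (S)-2-(benzyloxy)-N-methoxy-N-methylpropanamide, via acyl imidazole 13 (not isolated)
Conditions: CDI, CH2Cl2, rt; then MeNH(OMe)·HCl, rt
Reagents that add atoms: N,O-dimethylhydroxylamine hydrochloride, CNOC.Cl; 1,1'-carbonyldiimidazole, O=C(n1ccnc1)n1ccnc1 (its imidazole is present only in intermediate 13)
Why: Activation of the acid as its acyl imidazole and aminolysis give the Weinreb amide; an α-alkoxy acid cannot form an azlactone, so the purchased (S) centre should not epimerize under these near-neutral conditions.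

Step 10
Reactants: 11 (2S,3S)-2-[3-(benzyloxy)-4,5-dimethoxyphenyl]-5-bromo-7-methoxy-3-methyl-2,3-dihydro-1-benzofuran; 14 (S)-2-(benzyloxy)-N-methoxy-N-methylpropanamide
Product: 17 (2S)-2-(benzyloxy)-1-{(2S,3S)-2-[3-(benzyloxy)-4,5-dimethoxyphenyl]-7-methoxy-3-methyl-2,3-dihydro-1-benzofuran-5-yl}propan-1-one, via aryllithium 15 (not isolated), via lithium hemiaminal adduct 16 (not isolated)
Conditions: n-BuLi, THF, −78 °C; then 14, −78 to −20 °C; aq. NH4Cl
Reagents that add atoms: n-butyllithium, [Li]CCCC (its lithium stays only in intermediates 15 and 16; no atom of it is in 17)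
Why: Bromine–lithium exchange at −78 °C is faster than any deprotonation, and the aryllithium adds once to the Weinreb amide because the chelated tetrahedral adduct 16 collapses to the ketone only on quench (Weinreb ketone synthesis); C2' is not enolized in the cold and C2/C3 are untouched.

Step 11
Reactants: 17 (2S)-2-(benzyloxy)-1-{(2S,3S)-2-[3-(benzyloxy)-4,5-dimethoxyphenyl]-7-methoxy-3-methyl-2,3-dihydro-1-benzofuran-5-yl}propan-1-one
Product: 18 (1R,2S)-2-(benzyloxy)-1-{(2S,3S)-2-[3-(benzyloxy)-4,5-dimethoxyphenyl]-7-methoxy-3-methyl-2,3-dihydro-1-benzofuran-5-yl}propan-1-ol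
Conditions: Zn(BH4)2, Et2O, −20 °C
Reagents that add atoms: none
Why: Cram-chelate-controlled reduction: Zn(II) bridges the carbonyl oxygen and the α-benzyloxy oxygen and hydride is delivered to the carbonyl face opposite the C2' methyl group, which should give the anti (erythro) (1R,2S) alcohol by 1,2-induction from the lactate centre.

Step 12
Reactants: 18 (1R,2S)-2-(benzyloxy)-1-{(2S,3S)-2-[3-(benzyloxy)-4,5-dimethoxyphenyl]-7-methoxy-3-methyl-2,3-dihydro-1-benzofuran-5-yl}propan-1-ol
Product: 19 (1R,2S)-1-[(2S,3S)-2-(3-hydroxy-4,5-dimethoxyphenyl)-7-methoxy-3-methyl-2,3-dihydro-1-benzofuran-5-yl]propane-1,2-diol (CNP0229216.1)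
Conditions: H2 (1 atm), 10% Pd/C, EtOAc, rt
Reagents that add atoms: none
Why: Hydrogenolysis of the aryl benzyl ether and the secondary alkyl benzyl ether over Pd/C in a neutral solvent, where the secondary benzylic OH and the cyclic benzylic C2–O1 bond should be cleaved far more slowly and no stereocentre is touched.

**Compound list**

1 | 3-hydroxy-4,5-dimethoxybenzaldehyde | COc1cc(C=O)cc(O)c1OC | starting material
2 | 3-(benzyloxy)-4,5-dimethoxybenzaldehyde | COc1cc(C=O)cc(OCc2ccccc2)c1OC | intermediate
3 | [3-(benzyloxy)-4,5-dimethoxyphenyl]methanol | COc1cc(CO)cc(OCc2ccccc2)c1OC | intermediate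
4 | 1-(benzyloxy)-5-(bromomethyl)-2,3-dimethoxybenzene | COc1cc(CBr)cc(OCc2ccccc2)c1OC | intermediate
5 | 1-(2-hydroxy-3-methoxyphenyl)ethanone | CC(=O)c1cccc(OC)c1O | starting material
6 | 1-(5-bromo-2-hydroxy-3-methoxyphenyl)ethanone | CC(=O)c1cc(Br)cc(OC)c1O | intermediate
7 | 1-[2-{[3-(benzyloxy)-4,5-dimethoxyphenyl]methoxy}-5-bromo-3-methoxyphenyl]ethanone | CC(=O)c1cc(Br)cc(OC)c1OCc1cc(OC)c(OC)c(OCc2ccccc2)c1 | intermediate
8 | (E)-hydrazone of 7 | C/C(=N\N)c1cc(Br)cc(OC)c1OCc1cc(OC)c(OC)c(OCc2ccccc2)c1 | intermediate
9 | 1-{[3-(benzyloxy)-4,5-dimethoxyphenyl]methoxy}-4-bromo-2-(1-diazoethyl)-6-methoxybenzene | CC(=[N+]=[N-])c1cc(Br)cc(OC)c1OCc1cc(OC)c(OC)c(OCc2ccccc2)c1 | intermediate (not isolated)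
10 | (2R,3S)-2-[3-(benzyloxy)-4,5-dimethoxyphenyl]-5-bromo-7-methoxy-3-methyl-2,3-dihydro-1-benzofuran (cis) | COc1cc([C@@H]2Oc3c(OC)cc(Br)cc3[C@@H]2C)cc(OCc2ccccc2)c1OC | intermediate
11 | (2S,3S)-2-[3-(benzyloxy)-4,5-dimethoxyphenyl]-5-bromo-7-methoxy-3-methyl-2,3-dihydro-1-benzofuran (trans) | COc1cc([C@H]2Oc3c(OC)cc(Br)cc3[C@@H]2C)cc(OCc2ccccc2)c1OC | intermediate
12 | (S)-2-(benzyloxy)propanoic acid | C[C@H](OCc1ccccc1)C(=O)O | starting material
13 | (S)-2-(benzyloxy)-1-(1H-imidazol-1-yl)propan-1-one | C[C@H](OCc1ccccc1)C(=O)n1ccnc1 | intermediate (not isolated)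
14 | (S)-2-(benzyloxy)-N-methoxy-N-methylpropanamide | C[C@H](OCc1ccccc1)C(=O)N(C)OC | intermediate
15 | aryllithium from 11 (Li in place of Br at C5) | COc1cc([C@H]2Oc3c(OC)cc([Li])cc3[C@@H]2C)cc(OCc2ccccc2)c1OC | intermediate (not isolated)
16 | lithium hemiaminal adduct of 15 and 14 (new carbinol carbon undefined) | COc1cc([C@H]2Oc3c(OC)cc(C(O[Li])(N(C)OC)[C@H](C)OCc4ccccc4)cc3[C@@H]2C)cc(OCc2ccccc2)c1OC | intermediate (not isolated)
17 | (2S)-2-(benzyloxy)-1-{(2S,3S)-2-[3-(benzyloxy)-4,5-dimethoxyphenyl]-7-methoxy-3-methyl-2,3-dihydro-1-benzofuran-5-yl}propan-1-one | COc1cc([C@H]2Oc3c(OC)cc(C(=O)[C@H](C)OCc4ccccc4)cc3[C@@H]2C)cc(OCc2ccccc2)c1OC | intermediate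
18 | (1R,2S)-2-(benzyloxy)-1-{(2S,3S)-2-[3-(benzyloxy)-4,5-dimethoxyphenyl]-7-methoxy-3-methyl-2,3-dihydro-1-benzofuran-5-yl}propan-1-ol | COc1cc([C@H]2Oc3c(OC)cc([C@@H](O)[C@H](C)OCc4ccccc4)cc3[C@@H]2C)cc(OCc2ccccc2)c1OC | intermediate
19 | (1R,2S)-1-[(2S,3S)-2-(3-hydroxy-4,5-dimethoxyphenyl)-7-methoxy-3-methyl-2,3-dihydro-1-benzofuran-5-yl]propane-1,2-diol | COc1cc([C@H]2Oc3c(OC)cc([C@@H](O)[C@H](C)O)cc3[C@@H]2C)cc(O)c1OC | target

**Count and risks**

Total step count: 12. Longest linear sequence: 10 steps (steps 1, 2, 3, 5, 6, 7, 8, 10, 11, 12).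

Steps most likely to fail:

Step 7. The methyl-substituted carbene may undergo 1,2-hydride shift to a styrene, the labile aryl(methyl)diazo compound may dimerize to the azine, or facial selectivity may be eroded by the methoxy group next to the ether oxygen. Fallback (sets out from 7, returns at 11): the carbene is changed to a donor/acceptor carbene that has no hydrogen able to shift, and C3 is carried at the ester oxidation level so that the relay runs from C2 to C3 under base.
- Oxidative 1,2-aryl migration of ketone 7 (PhI(OAc)2, HC(OMe)3, cat. H2SO4, MeOH) should give methyl 2-[2-{[3-(benzyloxy)-4,5-dimethoxyphenyl]methoxy}-5-bromo-3-methoxyphenyl]acetate F1.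
- Diazo transfer (p-ABSA, DBU, MeCN) should give the aryldiazoacetate F2.
- Rh2(R-PTTL)4-catalysed intramolecular C–H insertion into the same ether CH2 (toluene, −60 °C, catalyst enantiomer chosen for 2S) should give the cis-(2S,3R) methyl ester F3.
- NaOMe/MeOH should epimerize C3 by enolization to the trans-(2S,3S) methyl ester F4.
- DIBAL-H should give the (2S,3R) primary alcohol F5.
- TsCl/pyridine should give the tosylate F6.
- LiBHEt3 (THF, 0 °C) should displace the tosylate by hydride to give 11.

Step 8. Heterolysis of C2–O1 may be sluggish because the para-methoxy group of the trioxygenated ring is twisted out of conjugation; forcing it risks proton loss from C3 of the open cation (erosion of the C3 centre) or loss of the benzyl ether. Fallback (sets out from 10, returns at 11; no new compound, F0): C2 is equilibrated without breaking the C–O bond, by reversible hydrogen-atom abstraction. A thiol catalyst (Ph3SiSH or methyl thioglycolate, about 10 mol %) with a radical initiator in benzene at 80 °C should generate a thiyl radical that abstracts the weakest, most hydridic C–H (C2–H, benzylic and α to O1) and returns hydrogen to the planar C2 radical. Thiol-catalysed radical epimerization at C–H next to ether oxygen is a known reaction type; C3–H, not α to oxygen, should be abstracted much more slowly.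

Step 12. Over-reduction: hydrogenolysis of the benzylic C1'–OH bond or of the benzylic C2–O1 ring bond may accompany debenzylation. Fallback (sets out from 17, returns at 19): deprotect before the reduction and without hydrogen, so that no benzylic alcohol ever meets Pd/H2. BCl3 with pentamethylbenzene (CH2Cl2, −78 °C) should remove both benzyl groups from ketone 17 to give (2S)-2-hydroxy-1-[(2S,3S)-2-(3-hydroxy-4,5-dimethoxyphenyl)-7-methoxy-3-methyl-2,3-dihydro-1-benzofuran-5-yl]propan-1-one F7; any reversible C2–O1 ionization at this stage only returns the trans ring. Zn(BH4)2 (excess, Et2O/THF, −20 °C) should then reduce the free α-hydroxy ketone through its zinc chelate to the anti diol 19.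

**Further compounds**

F1 | step 7 | methyl 2-[2-{[3-(benzyloxy)-4,5-dimethoxyphenyl]methoxy}-5-bromo-3-methoxyphenyl]acetate | COC(=O)Cc1cc(Br)cc(OC)c1OCc1cc(OC)c(OC)c(OCc2ccccc2)c1
F2 | step 7 | methyl 2-[2-{[3-(benzyloxy)-4,5-dimethoxyphenyl]methoxy}-5-bromo-3-methoxyphenyl]-2-diazoacetate | COC(=O)C(=[N+]=[N-])c1cc(Br)cc(OC)c1OCc1cc(OC)c(OC)c(OCc2ccccc2)c1
F3 | step 7 | methyl (2S,3R)-2-[3-(benzyloxy)-4,5-dimethoxyphenyl]-5-bromo-7-methoxy-2,3-dihydro-1-benzofuran-3-carboxylate (cis) | COc1cc([C@H]2Oc3c(OC)cc(Br)cc3[C@H]2C(=O)OC)cc(OCc2ccccc2)c1OC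
F4 | step 7 | methyl (2S,3S)-2-[3-(benzyloxy)-4,5-dimethoxyphenyl]-5-bromo-7-methoxy-2,3-dihydro-1-benzofuran-3-carboxylate (trans) | COc1cc([C@H]2Oc3c(OC)cc(Br)cc3[C@@H]2C(=O)OC)cc(OCc2ccccc2)c1OC
F5 | step 7 | [(2S,3R)-2-[3-(benzyloxy)-4,5-dimethoxyphenyl]-5-bromo-7-methoxy-2,3-dihydro-1-benzofuran-3-yl]methanol | COc1cc([C@H]2Oc3c(OC)cc(Br)cc3[C@@H]2CO)cc(OCc2ccccc2)c1OC
F6 | step 7 | [(2S,3R)-2-[3-(benzyloxy)-4,5-dimethoxyphenyl]-5-bromo-7-methoxy-2,3-dihydro-1-benzofuran-3-yl]methyl 4-methylbenzenesulfonate | COc1cc([C@H]2Oc3c(OC)cc(Br)cc3[C@@H]2COS(=O)(=O)c2ccc(C)cc2)cc(OCc2ccccc2)c1OC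
F0 | step 8 | none | none
F7 | step 12 | (2S)-2-hydroxy-1-[(2S,3S)-2-(3-hydroxy-4,5-dimethoxyphenyl)-7-methoxy-3-methyl-2,3-dihydro-1-benzofuran-5-yl]propan-1-one | COc1cc([C@H]2Oc3c(OC)cc(C(=O)[C@H](C)O)cc3[C@@H]2C)cc(O)c1OC
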